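A flask's slowness is the time τ in which its unreacted Q falls by a factor e, and each stretch of these flasks has its own τ.

| setting | green | amber | Monday's | Wednesday's |
|---|---|---|---|---|
| Q | 0.17 M | 0.17 M | 0.17 M | 0.17 M |
| J | 37 mM | 130 mM | 26 mM | 100 mM |
| temperature | 25 °C | 45 °C |  |  |
| remark | run made earlier | run made earlier | at 60 °C until 2.5 min, from then on at 30 °C | at 30 °C throughout |
| time |  |  | 8.0 min | 4.0 min |

| run | time / min | L / % |
|---|---|---|
| green | 4.00 | 5.6 |
| green | 12.0 | 17.3 |
| green | 25.0 | 30.8 |
| green | 30.0 | 37.3 |
| amber | 0.833 | 23.8 |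
| amber | 2.00 | 51.2 |
| amber | 5.00 | 77.2 |
| amber | 12.0 | 71.4 |

(scatter of a reading: 1 percentage point)

* which one finishes higher in amount of L, in percent of the Q charged ("neither" within 2 percentage points) (Monday's / Wednesday's / neither)
* amount of L at the end, in percent of the Q charged, Monday's
* amount of L at the end, in percent of the Q charged, Wednesday's

We freeze one thing: Q falls by a pseudo-first-order law, with the unreacted share going as exp(−t/τ) and 1/τ = s[J]. We let the specific rate s change with temperature, hold it fixed otherwise, and read all reacted Q as L. Green gives 0.421 /M/min from its last reading and 0.428 /M/min from the one at 12.0 min, which are close for a scatter of 1 percentage point. Amber gives 2.76 /M/min, read early because its L later falls from 77.2% to 71.4%. These two imply an activation energy of 74.2 kJ/mol, hence 9.75 /M/min at 60 °C and 0.689 /M/min at 30 °C, the specific rate at that temperature, which we carry.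

After its change of temperature, Monday's looks nearly like green: it has less J, 26 mM against 37 mM, but is warmer, 30 °C against 25 °C. Green's τ is 64.3 min, and Monday's τ at 30 °C is shorter, 55.8 min. Green needed 30.0 min to reach 37.3%, whereas Monday's gets 5.50 min at this pace, so t/τ is 0.0985. Monday's hot stretch, with τ of 3.94 min, earns 0.634, so in this reckoning it earns more of Monday's t/τ than the cool stretch. Wednesday's has τ of 14.5 min and t/τ of 0.276.

We commit to 51.9% for Monday's and 24.1% for Wednesday's.

The forecast says Monday's, with 48.5% (41% to 55%) for Monday's, from which, unlike us, it takes some L for loss to Z, and 23.3% (20% to 27%) for Wednesday's, adding: "The 60 °C extrapolation is the main uncertainty".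

Monday's ends at 62.8% and Wednesday's at 21.3%, so Monday's is higher.

    Q + J ⇌ X (K = 9.60 /M, k = 3.40 /M/s, Ea = 61.0 kJ/mol, ΔH = 9.00 kJ/mol)
    X → J + L (k = 0.0570 /s, Ea = 76.0 kJ/mol)
    L + J ⇌ Z + J, rate k3*[J]*[L] forward; the back reaction follows from the equilibrium constant (K = 1.60, k = 0.0120 /M/s, Ea = 50.0 kJ/mol, ΔH = −51.0 kJ/mol)
    (constants at 60 °C)

At 2.50 min, Monday's holds 58.3% of L, against the 47.0% our hot stretch gave. From there, the 40.8% of the charge outside L and Z, with s of 0.689 /M/min and so τ of 55.8 min, should gain 3.8 points, and Monday's gains 4.5 points. On Wednesday's, the same s gave 24.1%, while that flask ends with 21.3% of L and 22.6% of the Q charged standing as X.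

The earlier runs and the new flask were generated by integration for substances that don't exist, and the scatter is random.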